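**Retrosynthetic overview**

1. Numbering: C1 acetal CH, O2 ring oxygen, C3H=C4 enol ether, C5, C6 and C7 (cyclopropane CH; C6 on C5, C7 on C8), C8, C9, C10 (methyl carbinol), C11 (joins C10, C1, C5), C12 (quaternary cyclopropane carbon), C13 (its CH2OAc), C14–O–C15 (bridge from C12 to C4); rings A dihydropyran, B cycloheptane, C cyclopropane, D oxepane. The strategy rests on ring C: C5, C8 and C14 are all cis on it and C12 carries both CH2O arms, which is the signature of a syn addition across an achiral 3,3-bis(oxymethyl)cyclopropene steered from the C14 oxygen.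
2. Target ⇒ ring A opened to the C1/C3 dialdehyde (enol–hemiacetal closure and acetylations last) ⇒ ring B opened at C10–C11 (aldol of a ring A δ-lactone enolate onto the C10 methyl ketone) ⇒ ring D opened at C4–C5 (7-exo radical closure of an O14 2-bromoallyl ether onto the C5=C11 enoate).
3. The enoate ⇒ lactol of the all-cis cyclopropane carbaldehyde ⇒ C7–C8 and C5–C6 disconnections to cyclopropene 7, ketal Grignard reagent 9 and DMF 10 (three-component, ligand-controlled carbomagnesiation–formylation that desymmetrises 7 and sets C6, C7 and C12).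
4. Cyclopropene 7 ⇒ dimethyl malonate and trimethylsilylacetylene (diazo transfer, Rh2(OAc)4 cyclopropenation, desilylation, reduction, monosilylation).
5. Order of ring formation, forward: C (cyclopropene, then stereodefined cyclopropane) → D → A (as lactone) → B → A (re-closed as enol ether acetal).

Key step: step 7

Assumption: N-methylprolinol is taken as the enantiomer that directs the alkyl group to the enantiotopic alkene carbon that becomes C7 as drawn.

**Route**

Step 1
Reactants: 1 dimethyl malonate
Product: 2 dimethyl 2-diazomalonate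
Conditions: 4-acetamidobenzenesulfonyl azide, Et3N, MeCN, 0 °C → rt
Reagents that add atoms: 4-acetamidobenzenesulfonyl azide, CC(=O)Nc1ccc(cc1)S(=O)(=O)N=[N+]=[N-]
Why: Regitz diazo transfer to the doubly activated methylene is a standard, clean reaction with a sulfonyl azide and an amine base.

Step 2
Reactants: 2 dimethyl 2-diazomalonate; 3 trimethylsilylacetylene
Product: 4 dimethyl 2-(trimethylsilyl)cycloprop-2-ene-1,1-dicarboxylate
Conditions: Rh2(OAc)4 (1 mol %), 3 (excess), CH2Cl2, 40 °C, slow addition of 2
Reagents that add atoms: trimethylsilylacetylene (3), C#C[Si](C)(C)C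
Why: Rh2(OAc)4 turns the diazomalonate into an electrophilic rhodium carbene that adds to the terminal alkyne (carbene [2+1] cyclopropenation), the silyl group suppressing C–H insertion and stabilising the strained product.

Step 3
Reactants: 4 dimethyl 2-(trimethylsilyl)cycloprop-2-ene-1,1-dicarboxylate
Product: 5 dimethyl cycloprop-2-ene-1,1-dicarboxylate
Conditions: K2CO3 (cat.), MeOH/THF, 0 °C
Reagents that add atoms: none
Why: The sp-like cyclopropenyl C–Si bond is cleaved by methoxide (protodesilylation, as for an alkynylsilane), and the 3,3-disubstituted cyclopropene formed has no allylic hydrogen for ene dimerisation.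

Step 4
Reactants: 5 dimethyl cycloprop-2-ene-1,1-dicarboxylate
Product: 6 cycloprop-2-ene-1,1-diyldimethanol
Conditions: i-Bu2AlH (4.5 equiv), Et2O, −78 → 0 °C; Rochelle salt work-up
Reagents that add atoms: none
Why: i-Bu2AlH reduces both esters to primary alcohols (hydride reduction) and at low temperature should leave the strained alkene alone.

Step 5
Reactants: 6 cycloprop-2-ene-1,1-diyldimethanol
Product: 7 [1-({[tert-butyl(dimethyl)silyl]oxy}methyl)cycloprop-2-en-1-yl]methanol (achiral)
Conditions: NaH (1.0 equiv), THF, 0 °C; t-BuMe2SiCl (1.0 equiv), 0 °C → rt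
Reagents that add atoms: tert-butyldimethylsilyl chloride, CC(C)(C)[Si](C)(C)Cl
Why: Monosilylation of a symmetric diol through its monosodium alkoxide is a reliable way to the monoether, and the product keeps its mirror plane, so no stereochemical issue arises.

Step 6
Reactants: 8 2-(2-bromoethyl)-2-methyl-1,3-dioxolane
Product: 9 [2-(2-methyl-1,3-dioxolan-2-yl)ethyl]magnesium bromide
Conditions: Mg turnings (iodine crystal to start), THF, 20–25 °C
Reagents that add atoms: magnesium, [Mg]
Why: Magnesium insertion into the primary bromide (Grignard formation) is established for this ketal bromide when the temperature is kept near ambient.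

Step 7
Reactants: 7 cyclopropene monosilyl ether; 9 ketal Grignard reagent; 10 N,N-dimethylformamide
Product: 13 lactol of the all-cis cyclopropane carbaldehyde (O14 bonded to C5; anomer mixture), via cyclopropylmagnesium bromide 11 (not isolated), via hydroxy aldehyde 12 (not isolated)
Conditions: 9 (3.5 equiv), N-methylprolinol (1.5 equiv, whichever enantiomer delivers 13, premixed with 9), MeOH (1 equiv), THF/PhMe, −20 → 0 °C; then 10 (6 equiv), 0 °C → rt; aq NH4Cl
Reagents that add atoms: [2-(2-methyl-1,3-dioxolan-2-yl)ethyl]magnesium bromide (9), CC1(CC[Mg]Br)OCCO1; N,N-dimethylformamide (10), CN(C)C=O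
Why: The first equivalent of 9 converts the C14 hydroxyl of 7 into its magnesium alkoxide, which binds an alkylmagnesium unit carrying the chiral amino alkoxide and delivers it across the strained C6=C7 bond from the alkoxide face in a concerted syn carbometalation driven by release of cyclopropene strain. The closest known reaction type is the hydroxymethyl-directed, amino-alcohol-controlled enantioselective carbomagnesiation of 3-(hydroxymethyl)cyclopropenes with electrophilic capture of the cyclopropylmagnesium. The step forms C7–C8 and, after formylation of the configurationally stable cyclopropylmagnesium 11 by DMF with retention, C5–C6; it closes no skeletal ring, and the only ring formed is the reversible five-membered hemiacetal (5-exo-trig addition of O14 to the C5 aldehyde of 12) that stores the cis aldehyde as lactol 13. C12 becomes stereogenic through the facial choice made by the C14 alkoxide, the cis relation of C8 and C5 follows from syn addition and retentive trapping, and the absolute sense at C6 and C7 is set by the chiral ligand, which tells the two enantiotopic alkene carbons apart. The step thus needs facial selectivity, syn addition and enantiotopic-carbon selectivity, which are secured by the single coordinating alkoxide (the silyl ether on the other arm is a poor donor), by the concerted mechanism and by the ligand, respectively.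

Step 8
Reactants: 13 lactol; 14 methyl (triphenylphosphoranylidene)acetate
Product: 15 hydroxy enoate (methyl E-acrylate on C6: C5=C11–C1O2Me; free C14 hydroxyl)
Conditions: 14 (1.3 equiv), PhMe, 50 °C
Reagents that add atoms: methyl (triphenylphosphoranylidene)acetate (14), COC(=O)C=P(c1ccccc1)(c1ccccc1)c1ccccc1
Why: The lactol reacts through its open aldehyde with the stabilised ylide (Wittig olefination) to give the E-enoate under neutral conditions, which should keep the liberated C14 hydroxyl from adding back to C5.

Step 9
Reactants: 15 hydroxy enoate; 16 2,3-dibromopropene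
Product: 17 2-bromoallyl ether (O14–C15H2–C4(Br)=C3H2)
Conditions: 16 (2 equiv), AgOTf (1.5 equiv), 2,6-di-tert-butylpyridine (2 equiv), CH2Cl2, 0 °C → rt, dark
Reagents that add atoms: 2,3-dibromopropene (16), C=C(Br)CBr
Why: AgOTf turns the allylic bromide into a reactive allylic triflate that alkylates the neopentyl-type alcohol (silver-promoted Williamson-type etherification) with a hindered pyridine as acid scavenger, so that no alkoxide able to close onto the enoate is formed and the vinylic bromide is untouched.

Step 10
Reactants: 17 2-bromoallyl ether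
Product: 18 ring D ester (oxepane closed; exocyclic C4=C3H2; C5 bearing CH2CO2Me)
Conditions: Bu3SnH (1.3 equiv, syringe pump), AIBN (cat.), PhH, 80 °C, high dilution
Reagents that add atoms: none
Why: Bromine abstraction gives the C4 vinyl radical, which adds 7-exo-trig to C5 of the enoate (tin hydride radical cyclisation) and closes ring D; because C4 is tied to C12 through O14 and the enoate sits s-trans with H5 tucked between C8 and C14, C4 can only reach the C12-side face of C5, which sets C5 as in the target.

Step 11
Reactants: 18 ring D ester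
Product: 21 ring A δ-lactone fused to rings D and C (C4 epimers), via C3 alkylborane 19 (not isolated), via hydroxy ester 20 (not isolated)
Conditions: 9-BBN, THF, 0 °C → rt; NaBO3·4H2O, THF/H2O, rt; PPTS (cat.), PhMe, 50 °C
Reagents that add atoms: sodium perborate, [Na+].[Na+].O[B-]1(O)OO[B-](O)(O)OO1
Why: 9-BBN places boron on the terminal carbon of the 1,1-disubstituted alkene (anti-Markovnikov hydroboration–oxidation) and the primary C3 alcohol lactonises onto the C1 ester (6-exo-trig acyl substitution, first form of ring A); the C4 centre is formed without control, which is harmless because C4 becomes trigonal in step 17.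

Step 12
Reactants: 21 ring A δ-lactone
Product: 23 C11-bromo lactone (C11 epimers), via silyl ketene acetal 22 (not isolated)
Conditions: LiN(i-Pr)2, Me3SiCl, THF, −78 °C; NBS, THF, −78 °C
Reagents that add atoms: N-bromosuccinimide, O=C1CCC(=O)N1Br
Why: C11 is the only acidic position, so kinetic enolisation with silyl trapping and electrophilic bromination of the ketene acetal installs a regiospecific enolate precursor there, both bromide epimers leading to the same enolate.

Step 13
Reactants: 23 C11-bromo lactone
Product: 24 C11-bromo lactone methyl ketone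
Conditions: PPTS, acetone/H2O (9:1), 35 °C
Reagents that add atoms: water, O
Why: Mild acid hydrolysis of the dioxolane (ketal cleavage) frees the C10 methyl ketone under conditions that the α-bromo lactone and the primary silyl ether should tolerate.

Step 14
Reactants: 24 C11-bromo lactone methyl ketone
Product: 26 tetracyclic hydroxy lactone (ring B closed; C10 tertiary alcohol), via samarium enolate 25 (not isolated)
Conditions: SmI2 (2.5 equiv), THF, −78 °C, high dilution; aq NH4Cl
Reagents that add atoms: none
Why: Two-electron reduction of the C–Br bond gives the trivalent samarium lactone enolate at C11 only (samarium Reformatsky-type intramolecular aldol), which adds to the C10 ketone in a 7-(enolexo)-exo-trig closure of ring B; the tether from C6 reaches only the ring A face cis to C6, so H11 ends cis to H5, and in the chelated Zimmerman–Traxler-type transition state the samarium-bound ketone oxygen takes the crowded position gauche to C1 and C5 while the methyl points outward, which places the C10 hydroxyl cis to C1.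

Step 15
Reactants: 26 tetracyclic hydroxy lactone
Product: 27 C10 triethylsilyl ether
Conditions: Et3SiOTf, 2,6-lutidine, CH2Cl2, −78 → 0 °C
Reagents that add atoms: triethylsilyl trifluoromethanesulfonate, CC[Si](CC)(CC)OS(=O)(=O)C(F)(F)F
Why: A silyl triflate with a hindered base silylates the tertiary alcohol (silyl ether formation), so that it cannot add to the C3 aldehyde generated in step 17.

Step 16
Reactants: 27 C10 triethylsilyl ether
Product: 28 diol (C1H2OH and C3H2OH)
Conditions: LiAlH4, THF, 0 °C
Reagents that add atoms: none
Why: LiAlH4 reduces the lactone to the 1,5-diol (hydride reduction) and leaves the ether, the cyclopropane and both silyl ethers intact.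

Step 17
Reactants: 28 diol
Product: 30 ring A lactol (C1 hemiacetal; C3=C4 enol ether), via dialdehyde 29 (not isolated)
Conditions: (COCl)2, DMSO, CH2Cl2, −78 °C; Et3N, −78 → 0 °C; then PPTS (cat.), CH2Cl2, rt
Reagents that add atoms: none
Why: Swern oxidation activates both primary alcohols before base is added, so the 1,5-dialdehyde forms without lactone formation, and ring A closes when the less hindered C3 aldehyde enolises towards C4 and its enol oxygen adds to the C1 aldehyde (6-exo-trig enol–hemiacetal cyclisation, as with iridoid dialdehydes), the alternative C1=C11 enol being disfavoured next to the quaternary C10.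

Step 18
Reactants: 30 ring A lactol
Product: 31 C1 acetate
Conditions: Ac2O, pyridine, DMAP (cat.), CH2Cl2, 0 °C
Reagents that add atoms: acetic anhydride, CC(=O)OC(C)=O
Why: The equilibrating lactol is acetylated (DMAP-catalysed acyl transfer) preferentially as the axial anomer with the acetoxy group trans to the C10–C11 bond (anomeric effect and approach away from the neopentyl C10 group), which is the C1 configuration of the target.

Step 19
Reactants: 31 C1 acetate
Product: 32 diol (C13 and C10 hydroxyls free; C1 acetate kept)
Conditions: HF·pyridine, pyridine, THF, 0 °C → rt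
Reagents that add atoms: none
Why: Buffered HF·pyridine cleaves both silyl ethers (fluoride desilylation) under conditions mild enough for the acetal acetate and the enol ether, which is now locked and cannot be captured by the C10 hydroxyl.

Step 20
Reactants: 32 diol
Product: 33 target CNP0250836.3
Conditions: Ac2O, pyridine, CH2Cl2, 0 °C → rt
Reagents that add atoms: acetic anhydride, CC(=O)OC(C)=O
Why: Acetic anhydride with pyridine acetylates the primary C13 hydroxyl only (selective esterification), the tertiary C10 hydroxyl being inert without forcing acylation conditions.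

**Compound list**

1 | dimethyl malonate | COC(=O)CC(=O)OC | starting material
2 | dimethyl 2-diazomalonate | COC(=O)C(=[N+]=[N-])C(=O)OC | intermediate
3 | trimethylsilylacetylene | C#C[Si](C)(C)C | starting material
4 | dimethyl 2-(trimethylsilyl)cycloprop-2-ene-1,1-dicarboxylate | COC(=O)C1(C(=O)OC)C=C1[Si](C)(C)C | intermediate
5 | dimethyl cycloprop-2-ene-1,1-dicarboxylate | COC(=O)C1(C(=O)OC)C=C1 | intermediate
6 | cycloprop-2-ene-1,1-diyldimethanol | OCC1(CO)C=C1 | intermediate
7 | [1-({[tert-butyl(dimethyl)silyl]oxy}methyl)cycloprop-2-en-1-yl]methanol (achiral key precursor) | OCC1(CO[Si](C)(C)C(C)(C)C)C=C1 | intermediate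
8 | 2-(2-bromoethyl)-2-methyl-1,3-dioxolane | CC1(CCBr)OCCO1 | starting material
9 | [2-(2-methyl-1,3-dioxolan-2-yl)ethyl]magnesium bromide | CC1(CC[Mg]Br)OCCO1 | intermediate
10 | N,N-dimethylformamide | CN(C)C=O | starting material
11 | all-cis cyclopropylmagnesium bromide (MgBr on C6, ketal chain on C7, bromomagnesium alkoxide on C14, silyloxymethyl C13 trans) | CC(C)(C)[Si](C)(C)OC[C@@]1(CO[Mg]Br)[C@H]([Mg]Br)[C@@H]1CCC1(C)OCCO1 | intermediate (not isolated)
12 | all-cis hydroxy aldehyde (key product, open form: CHO on C6, ketal chain on C7, CH2OH and CH2OTBS on C12; C5, C8, C14 cis) | CC(C)(C)[Si](C)(C)OC[C@@]1(CO)[C@H](C=O)[C@@H]1CCC1(C)OCCO1 | intermediate (not isolated)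
13 | lactol of 12 (3-oxabicyclo[3.1.0]hexan-2-ol core, O14 bonded to C5, anomer mixture) | CC(C)(C)[Si](C)(C)OC[C@@]12COC(O)[C@@H]1[C@@H]2CCC1(C)OCCO1 | intermediate
14 | methyl (triphenylphosphoranylidene)acetate | COC(=O)C=P(c1ccccc1)(c1ccccc1)c1ccccc1 | starting material
15 | hydroxy enoate (methyl E-acrylate on C6, free C14 hydroxyl) | CC(C)(C)[Si](C)(C)OC[C@@]1(CO)[C@H](/C=C/C(=O)OC)[C@@H]1CCC1(C)OCCO1 | intermediate
16 | 2,3-dibromopropene | C=C(Br)CBr | starting material
17 | 2-bromoallyl ether of 15 | CC(C)(C)[Si](C)(C)OC[C@@]1(COCC(Br)=C)[C@H](/C=C/C(=O)OC)[C@@H]1CCC1(C)OCCO1 | intermediate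
18 | ring D ester (oxepane fused to ring C, exocyclic C4=C3H2, C5 bearing CH2CO2Me in the target configuration) | CC(C)(C)[Si](C)(C)OC[C@@]12COCC(=C)[C@@H](CC(=O)OC)[C@@H]1[C@@H]2CCC1(C)OCCO1 | intermediate
19 | C3 alkylborane (B-alkyl-9-borabicyclo[3.3.1]nonane; C4 epimers) | CC(C)(C)[Si](C)(C)OC[C@@]12COCC(CB3C4CCCC3CCC4)[C@@H](CC(=O)OC)[C@@H]1[C@@H]2CCC1(C)OCCO1 | intermediate (not isolated)
20 | hydroxy ester (C3H2OH; C4 epimers) | CC(C)(C)[Si](C)(C)OC[C@@]12COCC(CO)[C@@H](CC(=O)OC)[C@@H]1[C@@H]2CCC1(C)OCCO1 | intermediate (not isolated)
21 | ring A δ-lactone (C1(=O)–O2–C3H2) fused to rings D and C (C4 epimers) | CC(C)(C)[Si](C)(C)OC[C@@]12COCC3COC(=O)C[C@H]3[C@@H]1[C@@H]2CCC1(C)OCCO1 | intermediate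
22 | trimethylsilyl ketene acetal of 21 (C1=C11) | CC(C)(C)[Si](C)(C)OC[C@@]12COCC3COC(O[Si](C)(C)C)=C[C@H]3[C@@H]1[C@@H]2CCC1(C)OCCO1 | intermediate (not isolated)
23 | C11-bromo lactone (C11 epimers) | CC(C)(C)[Si](C)(C)OC[C@@]12COCC3COC(=O)C(Br)[C@H]3[C@@H]1[C@@H]2CCC1(C)OCCO1 | intermediate
24 | C11-bromo lactone methyl ketone | CC(C)(C)[Si](C)(C)OC[C@@]12COCC3COC(=O)C(Br)[C@H]3[C@@H]1[C@@H]2CCC(C)=O | intermediate
25 | trivalent samarium lactone enolate (C1=C11) | CC(C)(C)[Si](C)(C)OC[C@@]12COCC3COC(O[Sm](I)I)=C[C@H]3[C@@H]1[C@@H]2CCC(C)=O | intermediate (not isolated)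
26 | tetracyclic hydroxy lactone (rings A–D; H5 and H11 cis; C10 hydroxyl cis to C1) | CC(C)(C)[Si](C)(C)OC[C@@]12COCC3COC(=O)[C@@H]4[C@H]3[C@@H]1[C@@H]2CC[C@]4(C)O | intermediate
27 | C10 triethylsilyl ether of 26 | CC(C)(C)[Si](C)(C)OC[C@@]12COCC3COC(=O)[C@@H]4[C@H]3[C@@H]1[C@@H]2CC[C@]4(C)O[Si](CC)(CC)CC | intermediate
28 | diol (C1H2OH on C11, C3H2OH on C4) | CC(C)(C)[Si](C)(C)OC[C@@]12COCC(CO)[C@@H]3[C@@H]1[C@@H]2CC[C@](C)(O[Si](CC)(CC)CC)[C@@H]3CO | intermediate
29 | dialdehyde (C1HO, C3HO) | CC(C)(C)[Si](C)(C)OC[C@@]12COCC(C=O)[C@@H]3[C@@H]1[C@@H]2CC[C@](C)(O[Si](CC)(CC)CC)[C@@H]3C=O | intermediate (not isolated)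
30 | ring A lactol (C1 hemiacetal, anomer mixture; C3=C4 enol ether) | CC(C)(C)[Si](C)(C)OC[C@@]12COCC3=COC(O)[C@@H]4[C@H]3[C@@H]1[C@@H]2CC[C@]4(C)O[Si](CC)(CC)CC | intermediate
31 | C1 acetate (C13 silyl ether, C10 silyl ether) | CC(C)(C)[Si](C)(C)OC[C@@]12COCC3=CO[C@H](OC(C)=O)[C@@H]4[C@H]3[C@@H]1[C@@H]2CC[C@]4(C)O[Si](CC)(CC)CC | intermediate
32 | C1 acetate diol (C13 and C10 hydroxyls free) | OC[C@@]12COCC3=CO[C@H](OC(C)=O)[C@@H]4[C@H]3[C@@H]1[C@@H]2CC[C@]4(C)O | intermediate
33 | CNP0250836.3 | CC(=O)OC[C@@]12COCC3=CO[C@H](OC(C)=O)[C@@H]4[C@H]3[C@@H]1[C@@H]2CC[C@]4(C)O | target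

**Step count**

Total: 20 steps. Longest linear sequence: 19 steps (steps 1–5 and 7–20 from dimethyl malonate; step 6 is a one-step branch).

**Steps most likely to fail**

Step 14 (samarium aldol closing ring B). The samarium enolate may be protonated, or the ketone reduced, before the seven-membered ring closes; the ketone may also be attacked on the wrong face, which would give the C10 epimer. The fallback sets out from 21 and comes back at 28. It forms C10–C11 by cross-coupling and sets C10 by a directed epoxidation. The ketal of 21 is hydrolysed (PPTS, aqueous acetone) to keto lactone F1. The methyl ketone is converted into its terminal enol triflate F2 (KN(SiMe3)2, PhNTf2, THF, −78 °C). Palladium-catalysed intramolecular α-alkenylation of the lactone enolate (Pd2(dba)3, P(t-Bu)3, LiN(SiMe3)2, THF) closes ring B as the cis-fused exo-methylene lactone F3. LiAlH4 gives exo-methylene diol F4. Epoxidation directed by the homoallylic C1 hydroxyl (VO(acac)2, t-BuOOH) places the oxygen on the C1 side and gives spiro-epoxy diol F5. LiAlH4 opens the epoxide at its CH2 to triol F6, in which the C10 hydroxyl is cis to C1. Full silylation (Et3SiOTf, 2,6-lutidine) gives tris(triethylsilyl) ether F7, and selective methanolysis of its two primary triethylsilyl ethers (PPTS, MeOH, 0 °C) returns 28.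

Step 10 (7-exo radical closure of ring D). Hydrogen transfer from Bu3SnH, or a 1,6-hydrogen shift, may quench the vinyl radical before it reaches C5. The fallback sets out from 13 and comes back at 18. It builds ring D first and brings in C11 afterwards. Lactol 13 is annulated with trimethyl 2-phosphonoacrylate (NaH, THF, 0 °C → rt): oxa-Michael addition of O14 is followed by intramolecular Horner–Wadsworth–Emmons condensation with the C5 aldehyde, giving ring D enoate F8. i-Bu2AlH reduces the ester to ring D allylic alcohol F9. Johnson–Claisen rearrangement (MeC(OMe)3, EtCO2H cat., PhMe, not above 110 °C) then delivers the CH2CO2Me arm to C5 on the ring face away from cyclopropane carbon C7 and moves the double bond to C4=C3, which gives 18.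

Step 7 (key step). The ligand may discriminate poorly between the enantiotopic carbons C6 and C7 with this ketal-bearing primary Grignard reagent, or the cyclopropylmagnesium may be protonated before formylation. The fallback sets out from 7 and comes back at 13. It replaces asymmetric induction by separation of diastereomers. Racemic hydroxyl-directed carbomagnesiation of 7 with 9 (CuI 10 mol %, THF, −20 °C) is followed by trapping of the cyclopropylmagnesium with (1R,2S,5R)-menthyl (S)-p-toluenesulfinate. The two diastereomeric sulfoxides are separated by chromatography or crystallisation. The diastereomer with the carbon configuration of 13, p-tolylsulfinyl cyclopropane F10, undergoes sulfoxide–magnesium exchange (i-PrMgCl, THF, −78 °C) with retention at C6, and formylation with 10 gives 13.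

**Further compounds**

F1 | step 14 | keto lactone (21 with the ketal removed) | CC(C)(C)[Si](C)(C)OC[C@@]12COCC3COC(=O)C[C@H]3[C@@H]1[C@@H]2CCC(C)=O
F2 | step 14 | terminal enol triflate of F1 | CC(C)(C)[Si](C)(C)OC[C@@]12COCC3COC(=O)C[C@H]3[C@@H]1[C@@H]2CCC(=C)OS(=O)(=O)C(F)(F)F
F3 | step 14 | cis-fused exo-methylene lactone (ring B closed, C10=CH2) | CC(C)(C)[Si](C)(C)OC[C@@]12COCC3COC(=O)[C@@H]4[C@H]3[C@@H]1[C@@H]2CCC4=C
F4 | step 14 | exo-methylene diol | CC(C)(C)[Si](C)(C)OC[C@@]12COCC(CO)[C@@H]3[C@@H]1[C@@H]2CCC(=C)[C@@H]3CO
F5 | step 14 | spiro-epoxy diol (epoxide oxygen cis to C1) | CC(C)(C)[Si](C)(C)OC[C@@]12COCC(CO)[C@@H]3[C@@H]1[C@@H]2CC[C@@]4(CO4)[C@@H]3CO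
F6 | step 14 | triol (C10 hydroxyl cis to C1) | CC(C)(C)[Si](C)(C)OC[C@@]12COCC(CO)[C@@H]3[C@@H]1[C@@H]2CC[C@](C)(O)[C@@H]3CO
F7 | step 14 | tris(triethylsilyl) ether | CC(C)(C)[Si](C)(C)OC[C@@]12COCC(CO[Si](CC)(CC)CC)[C@@H]3[C@@H]1[C@@H]2CC[C@](C)(O[Si](CC)(CC)CC)[C@@H]3CO[Si](CC)(CC)CC
F8 | step 10 | ring D enoate (C4=C5, CO2Me on C4) | CC(C)(C)[Si](C)(C)OC[C@@]12COCC(C(=O)OC)=C[C@@H]1[C@@H]2CCC1(C)OCCO1
F9 | step 10 | ring D allylic alcohol (C4=C5, CH2OH on C4) | CC(C)(C)[Si](C)(C)OC[C@@]12COCC(CO)=C[C@@H]1[C@@H]2CCC1(C)OCCO1
F10 | step 7 | p-tolylsulfinyl cyclopropane (sulfoxide on C6, R at sulfur, carbon configuration of 13) | CC(C)(C)[Si](C)(C)OC[C@@]1(CO)[C@H]([S@@](=O)c2ccc(C)cc2)[C@@H]1CCC1(C)OCCO1
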